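**Retrosynthetic overview** (labdane numbering, C1–C20; ring A = C1–C5/C10, ring B = C5–C10)

1. Ring A is cut at C1–C2 and C5–C10: an intramolecular Diels–Alder reaction of the 2-siloxydiene C2=C3(OTBS)–C4(CH3)=C5 with the isopropenyl dienophile C10(CH3)=C1, linked by the chain C6–C7–C8–C9, closes rings A and B together (ring B through the same C5–C10 bond).
2. The enabling feature is ring A itself: the C1–C2 and C5–C10 bonds flank a C3/C4 pair that can sit at the enol-ether level (C3=C4 after cycloaddition). The temporary C3 oxygen delivers the C4 quaternary centre and is then removed; a C8 ketone in the tether becomes the C7=C8–CH3 unit.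
3. The acyclic triene is joined at C8–C9 by a tartrate-controlled allylboration that creates C9 and the isopropenyl group. C2–C8 come from (R)-3-hydroxy-γ-butyrolactone (C6 stereocentre); C1, C9–C16 and C20, with the finished (E)-enoate side chain, come from methyl geranate.
4. Ring order: A and B simultaneously in step 11; no later ring construction.

Key step: step 11

Assumption: (R)-3-hydroxy-γ-butyrolactone, methyl (E)-geranate and 3-(triphenylphosphoranylidene)butan-2-one are taken as purchasable; labdane locants are used for all intermediates.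

**Route**

Step 1
Reactants: 1 (R)-3-hydroxy-γ-butyrolactone
Product: 2 (4R)-4-[(tert-butyldimethylsilyl)oxy]oxolan-2-one
Conditions: TBSCl, imidazole, DMF, 25 °C
Reagents that add atoms: tert-butyldimethylsilyl chloride CC(C)(C)[Si](C)(C)Cl
Why: Standard silylation of the secondary alcohol; the future C6 stereocentre comes from the chiral pool and is not touched.

Step 2
Reactants: 2 (4R)-4-[(tert-butyldimethylsilyl)oxy]oxolan-2-one
Product: 3 (3R)-3-[(tert-butyldimethylsilyl)oxy]-4-hydroxy-N-methoxy-N-methylbutanamide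
Conditions: MeNH(OMe)·HCl, AlMe3, CH2Cl2, 0 → 25 °C; used crude
Reagents that add atoms: N,O-dimethylhydroxylamine hydrochloride CNOC.Cl
Why: Weinreb aminolysis of the lactone by the aluminium amide opens the ring and differentiates C5 (primary alcohol) from C8 (amide).

Step 3
Reactants: 3 (3R)-3-[(tert-butyldimethylsilyl)oxy]-4-hydroxy-N-methoxy-N-methylbutanamide
Product: 4 (3R)-3-[(tert-butyldimethylsilyl)oxy]-N-methoxy-N-methyl-4-oxobutanamide
Conditions: Dess–Martin periodinane, pyridine, CH2Cl2, 0 → 25 °C
Reagents that add atoms: none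
Why: Buffered Dess–Martin oxidation should give the α-silyloxy aldehyde (C5) without epimerising C6.

Step 4
Reactants: 4 (3R)-3-[(tert-butyldimethylsilyl)oxy]-N-methoxy-N-methyl-4-oxobutanamide
Product: 5 (3R,4E)-3-[(tert-butyldimethylsilyl)oxy]-N-methoxy-N,5-dimethyl-6-oxohept-4-enamide
Conditions: toluene, 80 °C
Reagents that add atoms: 3-(triphenylphosphoranylidene)butan-2-one CC(=O)C(C)=P(c1ccccc1)(c1ccccc1)c1ccccc1
Why: Wittig olefination with a stabilised acyl ylide should give the (E)-trisubstituted enone C4=C5 and brings in C2, C3, C4 and the C4 methyl.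

Step 5
Reactants: 5 (3R,4E)-3-[(tert-butyldimethylsilyl)oxy]-N-methoxy-N,5-dimethyl-6-oxohept-4-enamide
Product: 6 (3R,4E)-3,6-bis[(tert-butyldimethylsilyl)oxy]-N-methoxy-N,5-dimethylhepta-4,6-dienamide
Conditions: TBSOTf, Et3N, CH2Cl2, −78 → 0 °C
Reagents that add atoms: tert-butyldimethylsilyl trifluoromethanesulfonate CC(C)(C)[Si](C)(C)OS(=O)(=O)C(F)(F)F
Why: Soft enolisation of the methyl ketone on its CH3 side gives the cross-conjugated 2-siloxydiene; the Weinreb amide and the alkyl silyl ether are inert.

Step 6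
Reactants: 6 (3R,4E)-3,6-bis[(tert-butyldimethylsilyl)oxy]-N-methoxy-N,5-dimethylhepta-4,6-dienamide
Product: 7 (3R,4E)-3,6-bis[(tert-butyldimethylsilyl)oxy]-5-methylhepta-4,6-dienal
Conditions: i-Bu2AlH, THF, −78 °C; Rochelle salt work-up
Reagents that add atoms: none
Why: Weinreb amide reduction stops at the aldehyde (C8) through the chelated aluminium hemiaminal; the silyl dienol ether should survive hydride and a neutral work-up.

Step 7
Reactants: 8 methyl (2E)-3,7-dimethylocta-2,6-dienoate (methyl geranate)
Product: 9 methyl (2E,6E)-8-hydroxy-3,7-dimethylocta-2,6-dienoate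
Conditions: SeO2 (0.2 equiv), t-BuOOH (70% aq.), CH2Cl2, 25 °C
Reagents that add atoms: tert-butyl hydroperoxide CC(C)(C)OO
Why: Riley-type allylic oxidation (ene reaction, then [2,3]-shift) is selective for the (E)-methyl group of the electron-rich terminal alkene; the conjugated enoate is deactivated.

Step 8
Reactants: 9 methyl (2E,6E)-8-hydroxy-3,7-dimethylocta-2,6-dienoate
Product: 11 diisopropyl (4R,5R)-2-[(2E,6E)-8-methoxy-2,6-dimethyl-8-oxoocta-2,6-dien-1-yl]-1,3,2-dioxaborolane-4,5-dicarboxylate, via allylboronic acid 10 (not isolated)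
Conditions: B2(OH)4, [Pd(MeCN)4](BF4)2 (5 mol %), DMSO/MeOH, 25 °C; then (R,R)-diisopropyl tartrate, MgSO4, toluene, 25 °C, under argon
Reagents that add atoms: tetrahydroxydiboron OB(O)B(O)O; diisopropyl (R,R)-tartrate CC(C)OC(=O)[C@H](O)[C@@H](O)C(=O)OC(C)C
Why: Palladium-catalysed borylation of the allylic alcohol through an allylpalladium intermediate should give the linear (E)-allylboronic acid, which the tartrate esterifies to a Roush-type reagent; the enoate is tolerated.

Step 9
Reactants: 7 (3R,4E)-3,6-bis[(tert-butyldimethylsilyl)oxy]-5-methylhepta-4,6-dienal; 11 tartrate allylboronate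
Product: 12 methyl (2E,6S,7R,9R,10E)-9,12-bis[(tert-butyldimethylsilyl)oxy]-7-hydroxy-3,11-dimethyl-6-(prop-1-en-2-yl)trideca-2,10,12-trienoate
Conditions: toluene, 4 Å molecular sieves, −78 °C; then aq. NaHCO3
Reagents that add atoms: none
Why: Roush asymmetric allylboration through a closed chair transition state: the boronate adds through its γ-carbon (C9), which forms C8–C9 and creates the isopropenyl group C10=C1 by allylic transposition; the (E)-alkene gives the 8,9-anti product and the (R,R)-tartrate directs attack on the si face of the aldehyde, reinforced by the 1,3-anti preference of the β-silyloxy aldehyde, which sets C9 (and the temporary C8 carbinol).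

Step 10
Reactants: 12 homoallylic alcohol
Product: 13 methyl (2E,6S,9R,10E)-9,12-bis[(tert-butyldimethylsilyl)oxy]-3,11-dimethyl-7-oxo-6-(prop-1-en-2-yl)trideca-2,10,12-trienoate
Conditions: Dess–Martin periodinane, pyridine, CH2Cl2, 0 °C
Reagents that add atoms: none
Why: Buffered Dess–Martin oxidation should give the β,γ-unsaturated C8 ketone without epimerising C9 or moving the double bond into conjugation; the C8 stereocentre is erased as planned.

Step 11
Reactants: 13 triene ketone
Product: 14 methyl (2E)-5-[4,6-bis[(tert-butyldimethylsilyl)oxy]-5,8a-dimethyl-2-oxo-1,2,3,4,4a,7,8,8a-octahydronaphthalen-1-yl]-3-methylpent-2-enoate (trans-fused; C5, C6, C9, C10 as in the target; C3=C4 silyl enol ether; C8 ketone)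
Conditions: toluene (5 mM), BHT (cat.), 2,6-di-tert-butyl-4-methylpyridine (0.1 equiv), 180 °C, sealed tube
Reagents that add atoms: none
Why: Thermal, concerted but asynchronous intramolecular [4+2] cycloaddition of a 1,3,9-decatriene (type 1 intramolecular Diels–Alder), in which the electron-rich 2-siloxydiene C2=C3(OTBS)–C4(CH3)=C5 adds to the isopropenyl C10=C1 and bonds C2–C1 and C5–C10; the closest known reactions are thermal cyclisations of unactivated 1,7,9-decatrienes with 1,1-disubstituted dienophiles to angular-methyl octalins and cycloadditions of 2-siloxydienes. Ring A is closed as the new cyclohexene by both σ-bonds, and ring B is closed by the C5–C10 bond through the four-carbon tether in a chair-like exo (anti) arrangement, a 6-exo-type closure on the dienophile that gives the trans-decalin. C5 is controlled by the C6 stereocentre: A(1,3) strain with the C4 methyl holds H6 in the diene plane, the tether occupies the reacting face and the silyloxy group points away, so H5 and H6 end up anti and the C6 oxygen equatorial. C10 follows from the exo orientation of the tether, which places the small C20 methyl rather than the branched C9 under the C4-methyl/C3-siloxy edge of the diene, and the C9 side chain lies anti to the incoming diene carbon (equatorial), so the preset C6 and C9 centres are matched. The step needs regio-, peri- and trans-selectivity: the tether fixes the regiochemistry (in line with the siloxy para preference), the side-chain enoate and the C8 carbonyl are geometrically out of reach, and the (E)-C4=C5 geometry and acid-free conditions keep the diene intact.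

Step 12
Reactants: 14 octalone
Product: 15 enol triflate of 14 (C7=C8–OTf; all other groups unchanged)
Conditions: KN(SiMe3)2, THF, −78 °C; then PhNTf2, −78 → 0 °C
Reagents that add atoms: N-phenylbis(trifluoromethanesulfonimide) FC(F)(F)S(=O)(=O)N(c1ccccc1)S(=O)(=O)C(F)(F)F
Why: Kinetic deprotonation occurs at the C7 methylene and not at the hindered tertiary C9, and the equatorial C6 silyloxy group is poorly aligned for β-elimination; the enolate is trapped as the enol triflate and C9 keeps its configuration.

Step 13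
Reactants: 15 enol triflate
Product: 16 methyl (13E)-3,6-bis[(tert-butyldimethylsilyl)oxy]-4-methyl-18,19-dinorlabda-3,7,13-trien-15-oate of the target series (C8 methyl installed; C3=C4 silyl enol ether)
Conditions: Me2Zn, Pd(PPh3)4 (5 mol %), THF, 0 → 45 °C
Reagents that add atoms: dimethylzinc C[Zn]C
Why: Negishi-type cross-coupling of the enol triflate installs C17 and fixes the C7=C8 position; zerovalent palladium should not touch the silyl enol ether or the enoate.

Step 14
Reactants: 16 silyl enol ether
Product: 17 methyl (13E)-6-[(tert-butyldimethylsilyl)oxy]-18-hydroxy-3-oxolabda-7,13-dien-15-oate of the target series (C4: CH2OH trans to the C10 methyl; CH3 cis)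
Conditions: 37% aq. HCHO, Sc(OTf)3 (10 mol %), THF, 25 °C
Reagents that add atoms: formaldehyde C=O
Why: Mukaiyama-type aldol (hydroxymethylation) of the regiodefined silyl enol ether; formaldehyde should approach C4 on the face opposite the axial C10 methyl, so the new CH2OH is equatorial and trans to C20 and the C4 methyl becomes axial, which sets C4.

Step 15
Reactants: 17 β-hydroxy ketone
Product: 19 methyl (13E)-6-[(tert-butyldimethylsilyl)oxy]-18-hydroxylabda-7,13-dien-15-oate of the target series, via tosylhydrazone 18 (not isolated)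
Conditions: TsNHNH2, EtOH, 60 °C; then catecholborane, CHCl3, 0 °C; NaOAc·3H2O, 60 °C
Reagents that add atoms: none
Why: Caglioti-type deoxygenation: catecholborane reduces the C=N bond and the resulting diazene loses sulfinate and N2, which removes the temporary C3 oxygen without touching the enoate, the alkenes or the silyl ether.

Step 16
Reactants: 19 silyl ether
Product: 20 methyl (4S,5S,6R,9R,10S,13E)-6-hydroxy-4-(hydroxymethyl)-labda-7,13-dien-15-oate (target, CNP0149445.1)
Conditions: HF·pyridine, pyridine, THF, 0 → 25 °C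
Reagents that add atoms: none
Why: Fluoride cleavage of the secondary allylic TBS ether; buffered HF·pyridine should avoid ionisation of the allylic C6–O bond and leave the methyl ester intact.

**Compound list**

1 | (R)-3-hydroxy-γ-butyrolactone | O[C@H]1COC(=O)C1 | starting material
2 | (4R)-4-[(tert-butyldimethylsilyl)oxy]oxolan-2-one | CC(C)(C)[Si](C)(C)O[C@H]1COC(=O)C1 | intermediate
3 | (3R)-3-[(tert-butyldimethylsilyl)oxy]-4-hydroxy-N-methoxy-N-methylbutanamide | CON(C)C(=O)C[C@@H](O[Si](C)(C)C(C)(C)C)CO | intermediate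
4 | (3R)-3-[(tert-butyldimethylsilyl)oxy]-N-methoxy-N-methyl-4-oxobutanamide | CON(C)C(=O)C[C@@H](O[Si](C)(C)C(C)(C)C)C=O | intermediate
5 | (3R,4E)-3-[(tert-butyldimethylsilyl)oxy]-N-methoxy-N,5-dimethyl-6-oxohept-4-enamide | CON(C)C(=O)C[C@@H](O[Si](C)(C)C(C)(C)C)/C=C(\C)C(C)=O | intermediate
6 | (3R,4E)-3,6-bis[(tert-butyldimethylsilyl)oxy]-N-methoxy-N,5-dimethylhepta-4,6-dienamide | CON(C)C(=O)C[C@@H](O[Si](C)(C)C(C)(C)C)/C=C(\C)C(=C)O[Si](C)(C)C(C)(C)C | intermediate
7 | (3R,4E)-3,6-bis[(tert-butyldimethylsilyl)oxy]-5-methylhepta-4,6-dienal | O=CC[C@@H](O[Si](C)(C)C(C)(C)C)/C=C(\C)C(=C)O[Si](C)(C)C(C)(C)C | intermediate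
8 | methyl (2E)-3,7-dimethylocta-2,6-dienoate (methyl geranate) | COC(=O)/C=C(\C)CCC=C(C)C | starting material
9 | methyl (2E,6E)-8-hydroxy-3,7-dimethylocta-2,6-dienoate | COC(=O)/C=C(\C)CC/C=C(\C)CO | intermediate
10 | [(2E,6E)-8-methoxy-2,6-dimethyl-8-oxoocta-2,6-dien-1-yl]boronic acid | COC(=O)/C=C(\C)CC/C=C(\C)CB(O)O | intermediate
11 | diisopropyl (4R,5R)-2-[(2E,6E)-8-methoxy-2,6-dimethyl-8-oxoocta-2,6-dien-1-yl]-1,3,2-dioxaborolane-4,5-dicarboxylate | COC(=O)/C=C(\C)CC/C=C(\C)CB1O[C@@H](C(=O)OC(C)C)[C@H](C(=O)OC(C)C)O1 | intermediate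
12 | methyl (2E,6S,7R,9R,10E)-9,12-bis[(tert-butyldimethylsilyl)oxy]-7-hydroxy-3,11-dimethyl-6-(prop-1-en-2-yl)trideca-2,10,12-trienoate | COC(=O)/C=C(\C)CC[C@@H](C(C)=C)[C@H](O)C[C@@H](O[Si](C)(C)C(C)(C)C)/C=C(\C)C(=C)O[Si](C)(C)C(C)(C)C | intermediate
13 | methyl (2E,6S,9R,10E)-9,12-bis[(tert-butyldimethylsilyl)oxy]-3,11-dimethyl-7-oxo-6-(prop-1-en-2-yl)trideca-2,10,12-trienoate | COC(=O)/C=C(\C)CC[C@@H](C(C)=C)C(=O)C[C@@H](O[Si](C)(C)C(C)(C)C)/C=C(\C)C(=C)O[Si](C)(C)C(C)(C)C | intermediate
14 | trans-fused cycloadduct: 8-oxo octalin with C3=C4 silyl enol ether, 6-OTBS equatorial, C9 side chain equatorial, C10 methyl | COC(=O)/C=C(\C)CC[C@@H]1C(=O)C[C@@H](O[Si](C)(C)C(C)(C)C)[C@@H]2C(C)=C(O[Si](C)(C)C(C)(C)C)CC[C@@]12C | intermediate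
15 | C7=C8 enol triflate of 14 | COC(=O)/C=C(\C)CC[C@@H]1C(OS(=O)(=O)C(F)(F)F)=C[C@@H](O[Si](C)(C)C(C)(C)C)[C@@H]2C(C)=C(O[Si](C)(C)C(C)(C)C)CC[C@@]12C | intermediate
16 | 8-methyl-Δ7 octalin with C3=C4 silyl enol ether and 6-OTBS | COC(=O)/C=C(\C)CC[C@@H]1C(C)=C[C@@H](O[Si](C)(C)C(C)(C)C)[C@@H]2C(C)=C(O[Si](C)(C)C(C)(C)C)CC[C@@]12C | intermediate
17 | 3-ketone with C4 quaternary centre (CH2OH trans to the C10 methyl), 6-OTBS | COC(=O)/C=C(\C)CC[C@@H]1C(C)=C[C@@H](O[Si](C)(C)C(C)(C)C)[C@@H]2[C@@](C)(CO)C(=O)CC[C@@]12C | intermediate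
18 | C3 tosylhydrazone of 17 | COC(=O)/C=C(\C)CC[C@@H]1C(C)=C[C@@H](O[Si](C)(C)C(C)(C)C)[C@@H]2[C@@](C)(CO)C(=NNS(=O)(=O)c3ccc(C)cc3)CC[C@@]12C | intermediate
19 | 6-O-TBS ether of the target | COC(=O)/C=C(\C)CC[C@@H]1C(C)=C[C@@H](O[Si](C)(C)C(C)(C)C)[C@@H]2[C@@](C)(CO)CCC[C@@]12C | intermediate
20 | methyl (4S,5S,6R,9R,10S,13E)-6-hydroxy-4-(hydroxymethyl)-labda-7,13-dien-15-oate | COC(=O)/C=C(\C)CC[C@@H]1C(C)=C[C@@H](O)[C@@H]2[C@@](C)(CO)CCC[C@@]12C | target

**Totals**

Total step count: 16. Longest linear sequence: 14 steps (steps 1–6 and 9–16, from lactone 1).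

**Steps most likely to fail**

Step 11. The dienophile is unactivated, so the cycloaddition needs about 180 °C. At that temperature the β-silyloxy β,γ-unsaturated ketone may lose silanol, shift its double bond into conjugation or epimerise at C9 before it cyclises, and the trans ring-fusion preference may erode. The fallback moves the cycloaddition to the C8 alcohol oxidation level; it sets out from 12 and comes back at 14. Alcohol 12 is acetylated (Ac2O, pyridine, DMAP) to the 8-acetoxy triene F1, which has no enolisable carbonyl and can be heated to 200–220 °C. Cycloaddition should give the 8-acetoxy octalin F2, mild methanolysis (K2CO3, MeOH, 0 °C) the 8-hydroxy octalin F3, and buffered Dess–Martin oxidation returns to ketone 14. This cures thermal lability only; a cis-fused isomer would have to be removed by chromatography at 14.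

Step 14. The hindered tetrasubstituted silyl enol ether may be protodesilylated in the aqueous medium faster than it forms the C–C bond, or formaldehyde may attack the face syn to C20 because the equatorial C6 silyloxy group crowds the desired trajectory. The fallback replaces the aqueous aldol by an anhydrous alkoxymethylation; it sets out from 16 and comes back at 17. Silyl enol ether 16 is alkylated with 4-methoxybenzyl chloromethyl ether (cat. ZnBr2, CH2Cl2, −40 °C) to the PMB-protected hydroxymethyl ketone F4, and DDQ (CH2Cl2/pH 7 buffer) removes the PMB group to give 17.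

Step 15. Hydrazone formation at the C3 carbonyl next to the quaternary C4 may be incomplete, or the β-hydroxy ketone may lose formaldehyde by retro-aldol cleavage during condensation. The fallback is a radical deoxygenation; it sets out from 17 and comes back at 19. Ketone 17 is reduced (NaBH4, MeOH, 0 °C) to the 3,18-diol F5 and converted with 1,1'-thiocarbonyldiimidazole into the six-membered cyclic thionocarbonate F6. Barton–McCombie fragmentation (Bu3SnH, AIBN, toluene, 110 °C) cleaves the C3–O bond through the secondary radical, and hydrolysis of the remaining C18 thiolcarbonate on basic work-up gives 19.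

**Further compounds**

F1 | step 11 | methyl (2E,6S,7R,9R,10E)-7-acetoxy-9,12-bis[(tert-butyldimethylsilyl)oxy]-3,11-dimethyl-6-(prop-1-en-2-yl)trideca-2,10,12-trienoate | COC(=O)/C=C(\C)CC[C@@H](C(C)=C)[C@H](OC(C)=O)C[C@@H](O[Si](C)(C)C(C)(C)C)/C=C(\C)C(=C)O[Si](C)(C)C(C)(C)C
F2 | step 11 | 8-acetoxy octalin (trans-fused cycloadduct of F1) | COC(=O)/C=C(\C)CC[C@@H]1[C@H](OC(C)=O)C[C@@H](O[Si](C)(C)C(C)(C)C)[C@@H]2C(C)=C(O[Si](C)(C)C(C)(C)C)CC[C@@]12C
F3 | step 11 | 8-hydroxy octalin | COC(=O)/C=C(\C)CC[C@@H]1[C@H](O)C[C@@H](O[Si](C)(C)C(C)(C)C)[C@@H]2C(C)=C(O[Si](C)(C)C(C)(C)C)CC[C@@]12C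
F4 | step 14 | 18-O-(4-methoxybenzyl) ether of 17 | COC(=O)/C=C(\C)CC[C@@H]1C(C)=C[C@@H](O[Si](C)(C)C(C)(C)C)[C@@H]2[C@@](C)(COCc3ccc(OC)cc3)C(=O)CC[C@@]12C
F5 | step 15 | 3,18-diol (3-OH equatorial) | COC(=O)/C=C(\C)CC[C@@H]1C(C)=C[C@@H](O[Si](C)(C)C(C)(C)C)[C@@H]2[C@@](C)(CO)[C@H](O)CC[C@@]12C
F6 | step 15 | 3,18-cyclic thionocarbonate | COC(=O)/C=C(\C)CC[C@@H]1C(C)=C[C@@H](O[Si](C)(C)C(C)(C)C)[C@@H]2[C@@]3(C)COC(=S)O[C@@H]3CC[C@@]12C
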